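**Plan**

- Retrosynthesis: the upper C3–OH is traced back to a C3–I bond; then the C4–C4a bond of ring C is cut (iodocyclisation), followed by the O1–C2 ether bond, the C2–C3 bond (alkynyl plus aldehyde) and the C4–C6 bond to ring D (alkyne–aryl coupling).
- Enabling feature: upper C4 is bonded to ring A (at C4a) and to C6 of ring D while C3 bears oxygen. C3 and C4 are therefore the two carbons of a ring D aryl alkyne hung from ring A through O1–C2; electrophilic activation lets ring A add at C4 and leaves a C3–I bond as the site for the oxygen.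
- Forward: (+)-catechin is benzylated, blocked at C8 with bromine, iodinated at C6 and ethynylated. The alkyne is added to 3,4-bis(benzyloxy)benzaldehyde, the alcohol is etherified with 3-(benzyloxy)phenol, ring C is closed with I2, C3–I becomes C3=O and then C3–OH, and one hydrogenolysis unmasks everything.
- Stereochemistry: lower C2/C3 come from (+)-catechin. Upper C2 comes from an (R)-BINOL/Ti(OiPr)4-controlled alkynylzinc addition followed by an invertive Mitsunobu reaction. C4 comes from C2-directed protonation of the C3 enol (2,4-cis), and C3 from LiBH(s-Bu)3 attack anti to both aryl groups (all-cis 2R,3R,4S).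

Key step: step 9

Notation: rings A, B, C are the benzo ring, the 2-aryl ring and the pyran ring of the upper unit; rings D, E, F are the same for the catechin unit. "PBC-6-yl" is the (2R,3S)-3,5,7-tris(benzyloxy)-2-[3,4-bis(benzyloxy)phenyl]-8-bromochroman-6-yl group.

Remark: slow rotation about the C4–C6 bond to ring D in the 3-iodo and 3-boryl chromenes may show as rotamers; they are treated as one compound because this axis is no stereo-element of the target.

**Route**

Step 1
Reactants: 1 (+)-catechin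
Product: 2 (2R,3S)-5,7-bis(benzyloxy)-2-[3,4-bis(benzyloxy)phenyl]chroman-3-ol (5,7,3',4'-tetra-O-benzylcatechin)
Conditions: BnBr (4.4 equiv), K2CO3, DMF, 0 °C to rt
Reagents that add atoms: benzyl bromide, BrCc1ccccc1
Why: Williamson etherification in which K2CO3 deprotonates only the four phenols, so the secondary 3-OH stays free, and the mild base at low temperature limits C-benzylation and ring-opening epimerisation at C2.

Step 2
Reactants: 2 tetra-O-benzylcatechin
Product: 3 (2R,3S)-3,5,7-tris(benzyloxy)-2-[3,4-bis(benzyloxy)phenyl]chromane (penta-O-benzylcatechin)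
Conditions: NaH, BnBr, DMF, 0 °C to rt
Reagents that add atoms: benzyl bromide, BrCc1ccccc1
Why: Williamson etherification of the secondary alcohol through its sodium alkoxide, safe now that no free phenol can open ring F, and the extra benzyl group leaves in the final hydrogenolysis so no separate deprotection is needed.

Step 3
Reactants: 3 penta-O-benzylcatechin
Product: 4 (2R,3S)-3,5,7-tris(benzyloxy)-2-[3,4-bis(benzyloxy)phenyl]-8-bromochromane
Conditions: NBS (1.0 equiv), CH2Cl2, −40 °C to 0 °C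
Reagents that add atoms: N-bromosuccinimide, O=C1CCC(=O)N1Br
Why: Electrophilic aromatic bromination; of the two free positions of the phloroglucinol-type ring D, C8 is the more reactive towards NBS in benzylated catechins, so one equivalent at low temperature should install the blocking bromine there.

Step 4
Reactants: 4 8-bromo-penta-O-benzylcatechin
Product: 5 (2R,3S)-3,5,7-tris(benzyloxy)-2-[3,4-bis(benzyloxy)phenyl]-8-bromo-6-iodochromane
Conditions: NIS (1.2 equiv), CH2Cl2, 0 °C to rt, dark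
Reagents that add atoms: N-iodosuccinimide, O=C1CCC(=O)N1I
Why: Electrophilic aromatic iodination at C6, the only remaining position of the tri-oxygenated ring D, which is far more nucleophilic than the catechol diether ring E.

Step 5
Reactants: 5 8-bromo-6-iodo-penta-O-benzylcatechin; 6 trimethylsilylacetylene
Product: 7 (2R,3S)-3,5,7-tris(benzyloxy)-2-[3,4-bis(benzyloxy)phenyl]-8-bromo-6-[(trimethylsilyl)ethynyl]chromane
Conditions: PdCl2(PPh3)2 (5 mol%), CuI (10 mol%), Et3N/THF, 60 °C, sealed tube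
Reagents that add atoms: none
Why: Sonogashira coupling, in which zerovalent palladium inserts into the C6–I bond much faster than into the hindered, electron-rich C8–Br bond, so the blocking bromine survives.

Step 6
Reactants: 7 6-[(trimethylsilyl)ethynyl] compound
Product: 8 (2R,3S)-3,5,7-tris(benzyloxy)-2-[3,4-bis(benzyloxy)phenyl]-8-bromo-6-ethynylchromane (PBC-6-yl acetylene)
Conditions: K2CO3 (cat.), MeOH/THF, rt
Reagents that add atoms: none
Why: Base-catalysed methanolysis (protodesilylation) of the alkynyl C–Si bond, to which the aryl bromide and the benzyl ethers are inert.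

Step 7
Reactants: 8 PBC-6-yl acetylene; 9 3,4-bis(benzyloxy)benzaldehyde
Product: 11 (1S)-1-[3,4-bis(benzyloxy)phenyl]-3-(PBC-6-yl)prop-2-yn-1-ol, via alkynyl(ethyl)zinc 10 (not isolated)
Conditions: Et2Zn (1.1 equiv), toluene, reflux; then (R)-BINOL (20 mol%), Ti(OiPr)4 (50 mol%), CH2Cl2, rt; then 9 (1.3 equiv), rt; aq NH4Cl
Reagents that add atoms: none
Why: BINOL–titanium-catalysed enantioselective alkynylzinc addition to an aromatic aldehyde (aryl alkyne plus aryl aldehyde is its best-behaved pairing); the (R)-BINOL titanate delivers the alkynyl group of 10 to the Re face of the aldehyde and so sets the (S)-carbinol centre under catalyst control, the remote catechin stereocentres playing no part.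

Step 8
Reactants: 11 (1S)-propargylic alcohol; 12 3-(benzyloxy)phenol
Product: 13 1-(benzyloxy)-3-{[(1R)-1-[3,4-bis(benzyloxy)phenyl]-3-(PBC-6-yl)prop-2-yn-1-yl]oxy}benzene
Conditions: PPh3, DIAD, toluene, −20 °C to 0 °C
Reagents that add atoms: none
Why: Mitsunobu etherification, in which the phenol displaces the oxyphosphonium group by SN2 with inversion and turns the (S)-alcohol into the (R)-ether carrying the C2 configuration of the target; toluene and low temperature are chosen to hold back ionisation of the electron-rich benzylic position.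

Step 9
Reactants: 13 (1R)-aryl propargyl ether
Product: 14 (2R)-7-(benzyloxy)-2-[3,4-bis(benzyloxy)phenyl]-3-iodo-4-(PBC-6-yl)-2H-chromene
Conditions: I2 (2 equiv), NaHCO3 (2 equiv), MeNO2/CH2Cl2, 0 °C to rt, dark; aq Na2S2O3
Reagents that add atoms: iodine, II
Why: I2 turns the alkyne into an iodonium ion whose positive charge lies mainly on the carbon carrying the electron-rich ring D (the future C4); the ring A carbon para to the benzyloxy group adds there anti to iodine and NaHCO3 removes the proton of the Wheland intermediate (Friedel–Crafts-type alkyne arylation). The closest known reaction is the iodine-mediated electrophilic cyclisation of aryl propargyl ethers to 3-iodo-2H-chromenes. Ring C closes in the 6-endo-dig mode, which forms the C4–C4a bond and leaves iodine on C3; the 5-exo alternative would need charge on the carbon next to the oxygen-bearing C2. No stereocentre is created, and C2 keeps its configuration because none of its bonds takes part. The selectivity required is regiochemical on ring A, para and not ortho to the benzyloxy group, and it is secured by the crowding of the carbon between the two ring A oxygens together with para activation. Ring D offers no free position to iodine (C8 is brominated), and its benzyloxy oxygens could only attack the alkyne carbon remote from the cationic centre.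

Step 10
Reactants: 14 3-iodo-2H-chromene
Product: 15 (2S)-7-(benzyloxy)-2-[3,4-bis(benzyloxy)phenyl]-4-(PBC-6-yl)-3-(4,4,5,5-tetramethyl-1,3,2-dioxaborolan-2-yl)-2H-chromene (same C2 geometry as 14; the descriptor changes because boron ranks below carbon)
Conditions: B2pin2 (1.5 equiv), PdCl2(PPh3)2 (5 mol%), PPh3 (10 mol%), KOPh (1.5 equiv), toluene, 50 °C
Reagents that add atoms: bis(pinacolato)diboron, CC1(C)OB(OC1(C)C)B1OC(C)(C)C(C)(C)O1
Why: Miyaura borylation under the phenoxide conditions developed for alkenyl halides; oxidative addition of zerovalent palladium to the alkenyl C–I bond is far faster than to the hindered, electron-rich aryl C–Br bond, and the C2 stereocentre is not involved.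

Step 11
Reactants: 15 alkenyl boronate
Product: 17 (2R,4S)-7-(benzyloxy)-2-[3,4-bis(benzyloxy)phenyl]-4-(PBC-6-yl)chroman-3-one (2,4-cis), via enol 16 (not isolated)
Conditions: NaBO3·4H2O (3 equiv), THF/H2O, 0 °C to rt, argon
Reagents that add atoms: sodium perborate (NaBO3, used as the tetrahydrate), [Na+].[O-]OB=O
Why: Oxidation of the alkenylboronate (1,2-shift of carbon from boron to oxygen) gives the enol 16, whose tautomerisation sets C4: protonation occurs anti to the C2 aryl group and stays reversible through the enol, so the 2,4-cis ketone with both aryl groups pseudo-equatorial (4S) should result, while the mild perborate medium spares the less acidic C2–H.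

Step 12
Reactants: 17 2,4-cis flavan-3-one
Product: 18 (2R,3R,4S)-7-(benzyloxy)-2-[3,4-bis(benzyloxy)phenyl]-4-(PBC-6-yl)chroman-3-ol (all-cis)
Conditions: LiBH(s-Bu)3 (1.5 equiv), LiBr, THF, −78 °C; aq NH4Cl
Reagents that add atoms: none
Why: Diastereoselective ketone reduction with a bulky trialkylborohydride, which approaches the carbonyl from the face opposite to the two cis aryl groups and so places the new 3-OH cis to both (3R), as in the known conversion of flavan-3-ones into 2,3-cis flavan-3-ols.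

Step 13
Reactants: 18 protected all-cis dimer
Product: 19 (2R,3R,4S)-2-(3,4-dihydroxyphenyl)-4-[(2R,3S)-2-(3,4-dihydroxyphenyl)-3,5,7-trihydroxychroman-6-yl]chromane-3,7-diol (target, CNP0141631.2)
Conditions: H2 (1 atm), Pd(OH)2/C, Et3N (2 equiv), THF/MeOH/H2O, rt
Reagents that add atoms: none
Why: Catalytic hydrogenolysis, which should cleave the eight benzyl ethers and the aryl C–Br bond in one operation, while Et3N takes up HBr so that the acid-labile interflavan bond and the benzylic C2–O1 bonds are not endangered.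

**Compound list**

1 | (+)-catechin | O[C@H]1Cc2c(O)cc(O)cc2O[C@@H]1c1ccc(O)c(O)c1 | starting material
2 | (2R,3S)-5,7-bis(benzyloxy)-2-[3,4-bis(benzyloxy)phenyl]chroman-3-ol | c1c(OCc3ccccc3)cc2c(c1OCc1ccccc1)C[C@H](O)[C@@H](c1ccc(OCc3ccccc3)c(OCc3ccccc3)c1)O2 | intermediate
3 | (2R,3S)-3,5,7-tris(benzyloxy)-2-[3,4-bis(benzyloxy)phenyl]chromane | c1c(OCc3ccccc3)cc2c(c1OCc1ccccc1)C[C@H](OCc1ccccc1)[C@@H](c1ccc(OCc3ccccc3)c(OCc3ccccc3)c1)O2 | intermediate
4 | (2R,3S)-3,5,7-tris(benzyloxy)-2-[3,4-bis(benzyloxy)phenyl]-8-bromochromane | c1c(OCc3ccccc3)c(Br)c2c(c1OCc1ccccc1)C[C@H](OCc1ccccc1)[C@@H](c1ccc(OCc3ccccc3)c(OCc3ccccc3)c1)O2 | intermediate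
5 | (2R,3S)-3,5,7-tris(benzyloxy)-2-[3,4-bis(benzyloxy)phenyl]-8-bromo-6-iodochromane | Ic1c(OCc3ccccc3)c(Br)c2c(c1OCc1ccccc1)C[C@H](OCc1ccccc1)[C@@H](c1ccc(OCc3ccccc3)c(OCc3ccccc3)c1)O2 | intermediate
6 | trimethylsilylacetylene | C#C[Si](C)(C)C | starting material
7 | (2R,3S)-3,5,7-tris(benzyloxy)-2-[3,4-bis(benzyloxy)phenyl]-8-bromo-6-[(trimethylsilyl)ethynyl]chromane | C[Si](C)(C)C#Cc1c(OCc3ccccc3)c(Br)c2c(c1OCc1ccccc1)C[C@H](OCc1ccccc1)[C@@H](c1ccc(OCc3ccccc3)c(OCc3ccccc3)c1)O2 | intermediate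
8 | (2R,3S)-3,5,7-tris(benzyloxy)-2-[3,4-bis(benzyloxy)phenyl]-8-bromo-6-ethynylchromane | C#Cc1c(OCc3ccccc3)c(Br)c2c(c1OCc1ccccc1)C[C@H](OCc1ccccc1)[C@@H](c1ccc(OCc3ccccc3)c(OCc3ccccc3)c1)O2 | intermediate
9 | 3,4-bis(benzyloxy)benzaldehyde | O=Cc1ccc(OCc2ccccc2)c(OCc2ccccc2)c1 | starting material
10 | ethyl[(PBC-6-yl)ethynyl]zinc | CC[Zn]C#Cc1c(OCc3ccccc3)c(Br)c2c(c1OCc1ccccc1)C[C@H](OCc1ccccc1)[C@@H](c1ccc(OCc3ccccc3)c(OCc3ccccc3)c1)O2 | intermediate (not isolated)
11 | (1S)-1-[3,4-bis(benzyloxy)phenyl]-3-(PBC-6-yl)prop-2-yn-1-ol | O[C@@H](c1ccc(OCc3ccccc3)c(OCc3ccccc3)c1)C#Cc1c(OCc3ccccc3)c(Br)c2c(c1OCc1ccccc1)C[C@H](OCc1ccccc1)[C@@H](c1ccc(OCc3ccccc3)c(OCc3ccccc3)c1)O2 | intermediate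
12 | 3-(benzyloxy)phenol | Oc1cccc(OCc2ccccc2)c1 | starting material
13 | 1-(benzyloxy)-3-{[(1R)-1-[3,4-bis(benzyloxy)phenyl]-3-(PBC-6-yl)prop-2-yn-1-yl]oxy}benzene | c1ccccc1COc1cccc(c1)O[C@H](c1ccc(OCc3ccccc3)c(OCc3ccccc3)c1)C#Cc1c(OCc3ccccc3)c(Br)c2c(c1OCc1ccccc1)C[C@H](OCc1ccccc1)[C@@H](c1ccc(OCc3ccccc3)c(OCc3ccccc3)c1)O2 | intermediate
14 | (2R)-7-(benzyloxy)-2-[3,4-bis(benzyloxy)phenyl]-3-iodo-4-(PBC-6-yl)-2H-chromene | c1ccccc1COc1ccc2c(c1)O[C@H](c1ccc(OCc3ccccc3)c(OCc3ccccc3)c1)C(I)=C2c1c(OCc3ccccc3)c(Br)c2c(c1OCc1ccccc1)C[C@H](OCc1ccccc1)[C@@H](c1ccc(OCc3ccccc3)c(OCc3ccccc3)c1)O2 | intermediate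
15 | (2S)-7-(benzyloxy)-2-[3,4-bis(benzyloxy)phenyl]-4-(PBC-6-yl)-3-(4,4,5,5-tetramethyl-1,3,2-dioxaborolan-2-yl)-2H-chromene | c1ccccc1COc1ccc2c(c1)O[C@H](c1ccc(OCc3ccccc3)c(OCc3ccccc3)c1)C(B3OC(C)(C)C(C)(C)O3)=C2c1c(OCc3ccccc3)c(Br)c2c(c1OCc1ccccc1)C[C@H](OCc1ccccc1)[C@@H](c1ccc(OCc3ccccc3)c(OCc3ccccc3)c1)O2 | intermediate
16 | (2R)-7-(benzyloxy)-2-[3,4-bis(benzyloxy)phenyl]-4-(PBC-6-yl)-2H-chromen-3-ol (enol) | c1ccccc1COc1ccc2c(c1)O[C@H](c1ccc(OCc3ccccc3)c(OCc3ccccc3)c1)C(O)=C2c1c(OCc3ccccc3)c(Br)c2c(c1OCc1ccccc1)C[C@H](OCc1ccccc1)[C@@H](c1ccc(OCc3ccccc3)c(OCc3ccccc3)c1)O2 | intermediate (not isolated)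
17 | (2R,4S)-7-(benzyloxy)-2-[3,4-bis(benzyloxy)phenyl]-4-(PBC-6-yl)chroman-3-one | c1ccccc1COc1ccc2c(c1)O[C@H](c1ccc(OCc3ccccc3)c(OCc3ccccc3)c1)C(=O)[C@@H]2c1c(OCc3ccccc3)c(Br)c2c(c1OCc1ccccc1)C[C@H](OCc1ccccc1)[C@@H](c1ccc(OCc3ccccc3)c(OCc3ccccc3)c1)O2 | intermediate
18 | (2R,3R,4S)-7-(benzyloxy)-2-[3,4-bis(benzyloxy)phenyl]-4-(PBC-6-yl)chroman-3-ol | c1ccccc1COc1ccc2c(c1)O[C@H](c1ccc(OCc3ccccc3)c(OCc3ccccc3)c1)[C@H](O)[C@@H]2c1c(OCc3ccccc3)c(Br)c2c(c1OCc1ccccc1)C[C@H](OCc1ccccc1)[C@@H](c1ccc(OCc3ccccc3)c(OCc3ccccc3)c1)O2 | intermediate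
19 | (2R,3R,4S)-2-(3,4-dihydroxyphenyl)-4-[(2R,3S)-2-(3,4-dihydroxyphenyl)-3,5,7-trihydroxychroman-6-yl]chromane-3,7-diol | Oc1ccc2c(c1)O[C@H](c1ccc(O)c(O)c1)[C@H](O)[C@@H]2c1c(O)cc2c(c1O)C[C@H](O)[C@@H](c1ccc(O)c(O)c1)O2 | target

**Count and risks**

Total step count: 13. Longest linear sequence: 13 steps, from (+)-catechin 1 to 19; compounds 6, 9 and 12 are purchased.

Steps most likely to fail:

1. Step 9. The iodonium ion may be intercepted by a ring D benzyloxy oxygen (5-endo closure with loss of benzyl iodide), or iodine may substitute the activated ring A instead of activating the alkyne. Fallback, setting out from 13 and returning at 17: a cationic gold catalyst, (Ph3P)AuNTf2 (monovalent gold) in CH2Cl2 at rt, should effect the same 6-endo-dig closure as a hydroarylation. No iodide is present, so an oxonium ion formed at a benzyloxy oxygen cannot be dealkylated and can revert. This would give (2S)-7-(benzyloxy)-2-[3,4-bis(benzyloxy)phenyl]-4-(PBC-6-yl)-2H-chromene F1. Hydroboration with BH3·SMe2 anti to the C2 aryl group (boron to C3, hydrogen to the doubly benzylic C4), then NaBO3 oxidation, would give the 2,3-trans-3,4-trans alcohol (2R,3S,4S)-7-(benzyloxy)-2-[3,4-bis(benzyloxy)phenyl]-4-(PBC-6-yl)chroman-3-ol F2. Dess–Martin oxidation of F2 leads to ketone 17, which already has the 2,4-cis arrangement.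

2. Step 10. Oxidative addition and transmetalation at the tetrasubstituted alkenyl iodide, flanked by two aryl-bearing carbons, may be slow, so that protodeiodination or insertion into the C8–Br bond takes over. Fallback, setting out from 14 and returning at 15: iodine–magnesium exchange with iPrMgCl·LiCl in THF at −40 °C, where an alkenyl iodide exchanges far faster than a hindered aryl bromide, would give [(2R)-7-(benzyloxy)-2-[3,4-bis(benzyloxy)phenyl]-4-(PBC-6-yl)-2H-chromen-3-yl]magnesium chloride F3. This is trapped in the cold with 2-isopropoxy-4,4,5,5-tetramethyl-1,3,2-dioxaborolane to give boronate 15.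

3. Step 8. Ionisation of the oxyphosphonium intermediate at the electron-rich benzylic, propargylic carbon would erode the configuration destined for C2. Fallback, setting out from 8 and returning at 13: step 7 is run with (S)-BINOL to give (1R)-1-[3,4-bis(benzyloxy)phenyl]-3-(PBC-6-yl)prop-2-yn-1-ol F4. Its oxygen is then arylated with 1-(benzyloxy)-3-iodobenzene in an Ullmann-type C–O coupling (CuI, 3,4,7,8-tetramethyl-1,10-phenanthroline, Cs2CO3, toluene, 80 °C). Because the carbinol C–O bond is never broken, the configuration is retained and the product is ether 13.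

Further compounds
F1 | step 9 | (2S)-7-(benzyloxy)-2-[3,4-bis(benzyloxy)phenyl]-4-(PBC-6-yl)-2H-chromene | c1ccccc1COc1ccc2c(c1)O[C@H](c1ccc(OCc3ccccc3)c(OCc3ccccc3)c1)C=C2c1c(OCc3ccccc3)c(Br)c2c(c1OCc1ccccc1)C[C@H](OCc1ccccc1)[C@@H](c1ccc(OCc3ccccc3)c(OCc3ccccc3)c1)O2
F2 | step 9 | (2R,3S,4S)-7-(benzyloxy)-2-[3,4-bis(benzyloxy)phenyl]-4-(PBC-6-yl)chroman-3-ol | c1ccccc1COc1ccc2c(c1)O[C@H](c1ccc(OCc3ccccc3)c(OCc3ccccc3)c1)[C@@H](O)[C@@H]2c1c(OCc3ccccc3)c(Br)c2c(c1OCc1ccccc1)C[C@H](OCc1ccccc1)[C@@H](c1ccc(OCc3ccccc3)c(OCc3ccccc3)c1)O2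
F3 | step 10 | [(2R)-7-(benzyloxy)-2-[3,4-bis(benzyloxy)phenyl]-4-(PBC-6-yl)-2H-chromen-3-yl]magnesium chloride | c1ccccc1COc1ccc2c(c1)O[C@H](c1ccc(OCc3ccccc3)c(OCc3ccccc3)c1)C([Mg]Cl)=C2c1c(OCc3ccccc3)c(Br)c2c(c1OCc1ccccc1)C[C@H](OCc1ccccc1)[C@@H](c1ccc(OCc3ccccc3)c(OCc3ccccc3)c1)O2
F4 | step 8 | (1R)-1-[3,4-bis(benzyloxy)phenyl]-3-(PBC-6-yl)prop-2-yn-1-ol | O[C@H](c1ccc(OCc3ccccc3)c(OCc3ccccc3)c1)C#Cc1c(OCc3ccccc3)c(Br)c2c(c1OCc1ccccc1)C[C@H](OCc1ccccc1)[C@@H](c1ccc(OCc3ccccc3)c(OCc3ccccc3)c1)O2
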